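**Retrosynthetic overview**
- C7–aryl bond: Weinreb ketone synthesis from an (S)-2-aryloxypropanoic Weinreb amide and 3,4,5-trimethoxyphenylmagnesium bromide.
- C8–O bond: Mitsunobu etherification of the cinnamyl phenol with methyl (R)-lactate; the inversion sets (8S).
- Key C–C bond C7′–C8′: intermolecular aldol addition of the lithium enolate of ethyl acetate to O-TIPS-vanillin, then dehydration (E-alkene), ester reduction and O-methylation.
- No ring is formed: ring A (trimethoxyphenyl) comes from 5-bromo-1,2,3-trimethoxybenzene and ring B (guaiacyl) from vanillin.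

Assumption: the target is taken exactly as the given SMILES, the (S)-α-aryloxy ketone with the E alkene; locants C7/C8 and C7′–C9′ follow the neolignan name.

**Step 1**
Reactants: 1 vanillin (4-hydroxy-3-methoxybenzaldehyde)
Product: 2 3-methoxy-4-[(triisopropylsilyl)oxy]benzaldehyde
Conditions: TIPSCl (1.1 equiv), imidazole (2.2 equiv), DMF, 0 °C → rt
Reagents that add atoms: chlorotriisopropylsilane, CC(C)[Si](Cl)(C(C)C)C(C)C
Why: Imidazole-promoted O-silylation masks the acidic phenol as a bulky aryl TIPS ether that tolerates the enolate, hydride and alkoxide reagents of steps 2–5.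

**Step 2**
Reactants: 2 3-methoxy-4-[(triisopropylsilyl)oxy]benzaldehyde; 3 ethyl acetate
Product: 5 ethyl (±)-3-hydroxy-3-{3-methoxy-4-[(triisopropylsilyl)oxy]phenyl}propanoate, via lithium enolate CH2=C(OLi)OEt 4 (not isolated)
Conditions: LiN(iPr)2 (commercial solution, 1.15 equiv), 3 (1.2 equiv), THF, −78 °C, 30 min; then 2, −78 °C, 1 h; AcOH quench at −78 °C
Reagents that add atoms: none
Why: Directed crossed aldol addition, in which the ester enolate is formed completely at −78 °C before the non-enolisable aromatic aldehyde is added, so only the cross product forms; the new carbinol centre is racemic and is erased in step 3.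

**Step 3**
Reactants: 5 ethyl (±)-3-hydroxy-3-{3-methoxy-4-[(triisopropylsilyl)oxy]phenyl}propanoate
Product: 7 ethyl (E)-3-{3-methoxy-4-[(triisopropylsilyl)oxy]phenyl}prop-2-enoate, via benzylic mesylate 6 (not isolated)
Conditions: MsCl (1.3 equiv), Et3N (3 equiv), CH2Cl2, 0 °C; then DBU (2 equiv), 0 °C → rt
Reagents that add atoms: none
Why: Aldol dehydration by mesylation and E1cB-type β-elimination of the activated benzylic alcohol gives the conjugated cinnamate, whose E geometry is strongly favoured.

**Step 4**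
Reactants: 7 ethyl (E)-3-{3-methoxy-4-[(triisopropylsilyl)oxy]phenyl}prop-2-enoate
Product: 8 (E)-3-{3-methoxy-4-[(triisopropylsilyl)oxy]phenyl}prop-2-en-1-ol
Conditions: iBu2AlH (2.5 equiv), CH2Cl2, −78 °C; aq. potassium sodium tartrate (KNaC4H4O6) work-up
Reagents that add atoms: none
Why: Hydride 1,2-reduction of the α,β-unsaturated ester by iBu2AlH at low temperature gives the allylic alcohol without touching the alkene or the aryl silyl ether.

**Step 5**
Reactants: 8 (E)-3-{3-methoxy-4-[(triisopropylsilyl)oxy]phenyl}prop-2-en-1-ol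
Product: 10 triisopropyl{2-methoxy-4-[(E)-3-methoxyprop-1-en-1-yl]phenoxy}silane, via sodium alkoxide ArCH=CHCH2ONa 9 (not isolated)
Conditions: NaH (1.3 equiv), THF, 0 °C, 20 min; then MeI (3 equiv), 0 °C → rt
Reagents that add atoms: iodomethane, CI
Why: Williamson ether synthesis, in which the primary allylic alkoxide is methylated by MeI much faster than it can attack the hindered triisopropylsilyl group.

**Step 6**
Reactants: 10 triisopropyl{2-methoxy-4-[(E)-3-methoxyprop-1-en-1-yl]phenoxy}silane
Product: 11 2-methoxy-4-[(E)-3-methoxyprop-1-en-1-yl]phenol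
Conditions: Bu4NF (1.2 equiv), AcOH (1.2 equiv), THF, 0 °C
Reagents that add atoms: none
Why: Fluoride-driven desilylation of the aryl silyl ether, buffered with AcOH so that the sensitive 4-hydroxycinnamyl ether is released as the phenol and not left as a phenoxide.

**Step 7**
Reactants: 11 2-methoxy-4-[(E)-3-methoxyprop-1-en-1-yl]phenol; 12 methyl (R)-lactate (methyl (2R)-2-hydroxypropanoate)
Product: 13 methyl (2S)-2-{2-methoxy-4-[(E)-3-methoxyprop-1-en-1-yl]phenoxy}propanoate
Conditions: 12 (1.3 equiv), PPh3 (1.4 equiv), DIAD (1.4 equiv, added dropwise), THF, 0 °C → rt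
Reagents that add atoms: none
Why: Mitsunobu etherification, in which the phenol displaces the activated lactate hydroxyl by SN2 with clean inversion, so the (R) carbinol of 12 becomes the (S) aryl ether centre (C8) of the target.

**Step 8**
Reactants: 13 methyl (2S)-2-{2-methoxy-4-[(E)-3-methoxyprop-1-en-1-yl]phenoxy}propanoate
Product: 14 (2S)-2-{2-methoxy-4-[(E)-3-methoxyprop-1-en-1-yl]phenoxy}propanoic acid
Conditions: LiOH·H2O (1.5 equiv), THF/H2O 3:1, 0 °C; then cold 0.5 M HCl to pH 3, extraction
Reagents that add atoms: lithium hydroxide monohydrate, [Li+].[OH-].O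
Why: Ester saponification at 0 °C is faster than enolisation of the α-aryloxy ester, so C8 keeps its configuration, and the brief cold acidification spares the allylic methyl ether.

**Step 9**
Reactants: 14 (2S)-2-{2-methoxy-4-[(E)-3-methoxyprop-1-en-1-yl]phenoxy}propanoic acid
Product: 15 (2S)-N-methoxy-2-{2-methoxy-4-[(E)-3-methoxyprop-1-en-1-yl]phenoxy}-N-methylpropanamide
Conditions: MeNHOMe·HCl (1.3 equiv), EDC·HCl (1.3 equiv), HOBt (1.3 equiv), N-methylmorpholine (3 equiv), CH2Cl2, 0 °C → rt
Reagents that add atoms: N,O-dimethylhydroxylamine hydrochloride, CNOC.Cl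
Why: Carbodiimide/HOBt amide coupling under weakly basic conditions gives the Weinreb amide without epimerisation, because the α-aryloxy acid cannot form an azlactone and the activated acid is trapped quickly by the amine.

**Step 10**
Reactants: 15 (2S)-N-methoxy-2-{2-methoxy-4-[(E)-3-methoxyprop-1-en-1-yl]phenoxy}-N-methylpropanamide; 16 5-bromo-1,2,3-trimethoxybenzene
Product: 19 (2S)-2-{2-methoxy-4-[(E)-3-methoxyprop-1-en-1-yl]phenoxy}-1-(3,4,5-trimethoxyphenyl)propan-1-one, via Grignard reagent ArMgBr 17 (not isolated), via bromomagnesium hemiaminal chelate 18 (not isolated)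
Conditions: 16 (1.6 equiv), Mg turnings (1.8 equiv), I2 (cat.), THF, 40 °C → reflux; cool, add to 15 in THF, −20 → 0 °C; pour into cold sat. aq. NH4Cl
Reagents that add atoms: none
Why: Weinreb ketone synthesis, in which the aryl Grignard adds once to give the stable five-membered chelate 18 that collapses to the ketone only on the cold buffered quench, so neither over-addition nor base-mediated epimerisation at C8 occurs and the target is obtained.

**Compound list**
1 | vanillin (4-hydroxy-3-methoxybenzaldehyde) | COc1cc(C=O)ccc1O | starting material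
2 | 3-methoxy-4-[(triisopropylsilyl)oxy]benzaldehyde | COc1cc(C=O)ccc1O[Si](C(C)C)(C(C)C)C(C)C | intermediate
3 | ethyl acetate | CCOC(C)=O | starting material
4 | lithium enolate of ethyl acetate (lithium 1-ethoxyethen-1-olate) | [Li+].C=C([O-])OCC | intermediate (not isolated)
5 | ethyl (±)-3-hydroxy-3-{3-methoxy-4-[(triisopropylsilyl)oxy]phenyl}propanoate (racemic at C3) | CCOC(=O)CC(O)c1ccc(O[Si](C(C)C)(C(C)C)C(C)C)c(OC)c1 | intermediate
6 | ethyl (±)-3-{3-methoxy-4-[(triisopropylsilyl)oxy]phenyl}-3-[(methylsulfonyl)oxy]propanoate | CCOC(=O)CC(OS(C)(=O)=O)c1ccc(O[Si](C(C)C)(C(C)C)C(C)C)c(OC)c1 | intermediate (not isolated)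
7 | ethyl (E)-3-{3-methoxy-4-[(triisopropylsilyl)oxy]phenyl}prop-2-enoate | CCOC(=O)/C=C/c1ccc(O[Si](C(C)C)(C(C)C)C(C)C)c(OC)c1 | intermediate
8 | (E)-3-{3-methoxy-4-[(triisopropylsilyl)oxy]phenyl}prop-2-en-1-ol | OC/C=C/c1ccc(O[Si](C(C)C)(C(C)C)C(C)C)c(OC)c1 | intermediate
9 | sodium (E)-3-{3-methoxy-4-[(triisopropylsilyl)oxy]phenyl}prop-2-en-1-olate | [Na+].[O-]C/C=C/c1ccc(O[Si](C(C)C)(C(C)C)C(C)C)c(OC)c1 | intermediate (not isolated)
10 | triisopropyl{2-methoxy-4-[(E)-3-methoxyprop-1-en-1-yl]phenoxy}silane | COC/C=C/c1ccc(O[Si](C(C)C)(C(C)C)C(C)C)c(OC)c1 | intermediate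
11 | 2-methoxy-4-[(E)-3-methoxyprop-1-en-1-yl]phenol | COC/C=C/c1ccc(O)c(OC)c1 | intermediate
12 | methyl (R)-lactate (methyl (2R)-2-hydroxypropanoate) | C[C@@H](O)C(=O)OC | starting material
13 | methyl (2S)-2-{2-methoxy-4-[(E)-3-methoxyprop-1-en-1-yl]phenoxy}propanoate | COC/C=C/c1ccc(O[C@@H](C)C(=O)OC)c(OC)c1 | intermediate
14 | (2S)-2-{2-methoxy-4-[(E)-3-methoxyprop-1-en-1-yl]phenoxy}propanoic acid | COC/C=C/c1ccc(O[C@@H](C)C(=O)O)c(OC)c1 | intermediate
15 | (2S)-N-methoxy-2-{2-methoxy-4-[(E)-3-methoxyprop-1-en-1-yl]phenoxy}-N-methylpropanamide | COC/C=C/c1ccc(O[C@@H](C)C(=O)N(C)OC)c(OC)c1 | intermediate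
16 | 5-bromo-1,2,3-trimethoxybenzene | COc1cc(Br)cc(OC)c1OC | starting material
17 | (3,4,5-trimethoxyphenyl)magnesium bromide | COc1cc([Mg]Br)cc(OC)c1OC | intermediate (not isolated)
18 | bromomagnesium (2S)-1-[methoxy(methyl)amino]-2-{2-methoxy-4-[(E)-3-methoxyprop-1-en-1-yl]phenoxy}-1-(3,4,5-trimethoxyphenyl)propan-1-olate (tetrahedral chelate, C1 unassigned) | COC/C=C/c1ccc(O[C@@H](C)C(O[Mg]Br)(N(C)OC)c2cc(OC)c(OC)c(OC)c2)c(OC)c1 | intermediate (not isolated)
19 | (2S)-2-{2-methoxy-4-[(E)-3-methoxyprop-1-en-1-yl]phenoxy}-1-(3,4,5-trimethoxyphenyl)propan-1-one, (8S,7′E)-3,4,5,3′,9′-pentamethoxy-7-oxo-8-O-4′-neolignan | COC/C=C/c1ccc(O[C@@H](C)C(=O)c2cc(OC)c(OC)c(OC)c2)c(OC)c1 | target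

**Totals**
Total step count: 10. Longest linear sequence: 10 steps (1 → 19); 3, 12 and 16 enter as purchased materials.

**Steps most likely to fail, and fallbacks**

Step 10 (Grignard on the α-aryloxy Weinreb amide). The risks are enolisation of 15 by the basic Grignard and partial loss of ee at C8. The fallback sets out from 15 and comes back at 19. Reduce 15 with iBu2AlH in THF at −78 °C to (2S)-2-{2-methoxy-4-[(E)-3-methoxyprop-1-en-1-yl]phenoxy}propanal F3 and use it crude at once. Add the Grignard reagent 17 at −78 °C, where addition to the aldehyde is much faster than deprotonation, to give (2S)-2-{2-methoxy-4-[(E)-3-methoxyprop-1-en-1-yl]phenoxy}-1-(3,4,5-trimethoxyphenyl)propan-1-ol F4 as a mixture of C7 epimers. Oxidise both epimers with Dess–Martin periodinane buffered by NaHCO3 in CH2Cl2 to converge on 19 under non-basic conditions.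

Step 7 (Mitsunobu with the electron-rich, ortho-substituted phenol). The risks are sluggish coupling, alkylated hydrazide by-product and difficult removal of Ph3PO. The fallback sets out from 12 and comes back at 13. Convert 12 with TsCl, Et3N and catalytic DMAP in CH2Cl2 into methyl (2R)-2-{[(4-methylphenyl)sulfonyl]oxy}propanoate F2. Displace the sulfonate with phenol 11 and K2CO3 in MeCN at 50 °C; this classical SN2 etherification gives the same inversion to (S)-13 without any phosphine or azo reagent.

Step 5 (alkoxide methylation beside an aryl silyl ether). The risk is silyl migration or cleavage triggered by the sodium alkoxide. The fallback sets out from 8 and comes back at 10. Acylate 8 with methyl chloroformate and pyridine in CH2Cl2 at 0 °C to give (E)-3-{3-methoxy-4-[(triisopropylsilyl)oxy]phenyl}prop-2-en-1-yl methyl carbonate F1. Warm F1 with 5 mol % Pd(PPh3)4 (zerovalent palladium) in THF/MeOH at 50 °C. Decarboxylative allylic etherification through the π-cinnamyl palladium methoxide delivers methoxide to the unhindered terminus and gives the linear E ether 10 without any strong base.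

**Further compounds**
F1 | step 5 | (E)-3-{3-methoxy-4-[(triisopropylsilyl)oxy]phenyl}prop-2-en-1-yl methyl carbonate | COC(=O)OC/C=C/c1ccc(O[Si](C(C)C)(C(C)C)C(C)C)c(OC)c1
F2 | step 7 | methyl (2R)-2-{[(4-methylphenyl)sulfonyl]oxy}propanoate | C[C@@H](OS(=O)(=O)c1ccc(C)cc1)C(=O)OC
F3 | step 10 | (2S)-2-{2-methoxy-4-[(E)-3-methoxyprop-1-en-1-yl]phenoxy}propanal | COC/C=C/c1ccc(O[C@@H](C)C=O)c(OC)c1
F4 | step 10 | (2S)-2-{2-methoxy-4-[(E)-3-methoxyprop-1-en-1-yl]phenoxy}-1-(3,4,5-trimethoxyphenyl)propan-1-ol (mixture of C1 epimers) | COC/C=C/c1ccc(O[C@@H](C)C(O)c2cc(OC)c(OC)c(OC)c2)c(OC)c1
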